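**Plan**

- Retrosynthetic cuts, in order: the three ester C–O bonds and the C3 and C9 carbinol C–H bonds (back to an enedione); C8–C9 together with C12–O (borylative diene–aldehyde ring closure); C7–C11 and C7=C8 (isopropenyl addition and methylenation at a lactone carbonyl); C1–C2 and C5–C6 (Diels–Alder reaction).
- Forward order: a δ-lactone that is ring B with O in place of C8 is made first, ring A is fused onto it by a Diels–Alder reaction, the lactone is opened to a dienyl aldehyde, and ring B is closed last at C8–C9.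
- Enabling feature: the array C9(O)–C8H2–C7(=C11)–C12H2(O) around the exocyclic tetrasubstituted alkene of ring B is the 1,4-adduct of an aldehyde carbon and an oxygen across a butadiene C8=C7–C11=C12 carried on C6 of ring A.
- Stereochemistry: C10 is bought (Roche ester). C1 and C6 are relayed from it in the Diels–Alder reaction. The alkene geometry comes from the nickelacycle. C3 and C9 are set together by convex-face hydride delivery to the cis-fused dione.
- Remark on labels: atoms carry cadinane numbers (C1/C6 ring fusion, C3 and C9 acetoxy carbons, C4=C5, C7=C11, C10 the methyl-bearing carbon, C12 the formyloxymethyl carbon).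

Key step: step 9

**Route**

Step 1
Reactants: 1 methyl (R)-3-hydroxy-2-methylpropanoate
Product: 2 methyl (R)-3-[(tert-butyldimethylsilyl)oxy]-2-methylpropanoate
Conditions: t-BuMe2SiCl, imidazole, CH2Cl2, 0 °C to rt
Reagents that add atoms: tert-butyldimethylsilyl chloride, CC(C)(C)[Si](C)(C)Cl
Why: Standard silyl ether protection of a primary alcohol; the stereocentre is not touched.

Step 2
Reactants: 2 methyl (R)-3-[(tert-butyldimethylsilyl)oxy]-2-methylpropanoate
Product: 3 (R)-3-[(tert-butyldimethylsilyl)oxy]-2-methylpropanal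
Conditions: i-Bu2AlH (1.05 equiv), CH2Cl2, −78 °C; aqueous work-up, used crude
Reagents that add atoms: none
Why: Partial reduction of an ester by i-Bu2AlH stops at the aldehyde because the tetrahedral aluminate persists at low temperature; the labile α-centre is preserved by using the aldehyde cold and crude.

Step 3
Reactants: 3 (R)-3-[(tert-butyldimethylsilyl)oxy]-2-methylpropanal
Product: 5 (5S)-5-methyl-5,6-dihydro-2H-pyran-2-one, via Z-enoate 4 (not isolated)
Conditions: (CF3CH2O)2P(O)CH2CO2Me, KN(SiMe3)2, 18-crown-6, THF, −78 °C; then aq. HF, MeCN, rt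
Reagents that add atoms: methyl bis(2,2,2-trifluoroethyl)phosphonoacetate, COC(=O)CP(=O)(OCC(F)(F)F)OCC(F)(F)F
Why: The Still–Gennari variant of the Horner–Wadsworth–Emmons reaction should give the Z-enoate, and desilylation lets the freed hydroxyl close onto the cis ester (lactonisation); C10 is not touched.

Step 4
Reactants: 6 3-methylbut-3-en-2-one
Product: 7 triisopropyl[(3-methylbuta-1,3-dien-2-yl)oxy]silane
Conditions: i-Pr3SiOTf, Et3N, Et2O, 0 °C to rt
Reagents that add atoms: triisopropylsilyl trifluoromethanesulfonate, CC(C)[Si](C(C)C)(C(C)C)OS(=O)(=O)C(F)(F)F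
Why: Soft enolisation toward the only α-methyl group and O-silylation (silyl dienol ether formation) should give the 2-silyloxydiene.

Step 5
Reactants: 5 (5S)-5-methyl-5,6-dihydro-2H-pyran-2-one; 7 triisopropyl[(3-methylbuta-1,3-dien-2-yl)oxy]silane
Product: 8 (4S,4aS,8aS)-4,7-dimethyl-6-[(triisopropylsilyl)oxy]-3,4,4a,5,8,8a-hexahydro-1H-isochromen-1-one (cis-fused)
Conditions: Me2AlCl (1.1 equiv), CH2Cl2, −78 to −20 °C
Reagents that add atoms: none
Why: Lewis-acid-promoted Diels–Alder reaction in which the silyloxy group makes C2 the nucleophilic diene terminus, so C2 should bond to the lactone β-carbon C1 ("para" orientation, overriding the methyl group); the ring of the dienophile forces the cis C1/C6 fusion and the diene should add anti to the C10 methyl group, so C1 and C6 are set from C10.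

Step 6
Reactants: 8 (4S,4aS,8aS)-4,7-dimethyl-6-[(triisopropylsilyl)oxy]-3,4,4a,5,8,8a-hexahydro-1H-isochromen-1-one
Product: 10 1-[(1S,6S)-6-[(2S)-1-hydroxypropan-2-yl]-3-methyl-4-[(triisopropylsilyl)oxy]cyclohex-3-en-1-yl]-2-methylprop-2-en-1-one (in equilibrium with its cyclic hemiketal), via magnesium hemiketal 9 (not isolated)
Conditions: CH2=C(CH3)MgBr (1.2 equiv), THF, −78 °C; then NH4Cl aq.
Reagents that add atoms: isopropenylmagnesium bromide, CC(=C)[Mg]Br
Why: Acyl substitution of a lactone by an alkenyl Grignard reagent should stop after one addition because the magnesium hemiketal survives at −78 °C and releases the enone only on quench; no stereocentre is involved.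

Step 7
Reactants: 10 the hydroxy enone above
Product: 11 (2S)-2-[(1R,6S)-4-methyl-6-(3-methylbuta-1,3-dien-2-yl)-3-[(triisopropylsilyl)oxy]cyclohex-3-en-1-yl]propan-1-ol
Conditions: Zn, CH2Br2, TiCl4 (pre-formed reagent, excess), THF/CH2Cl2, 0 °C to rt
Reagents that add atoms: dibromomethane, BrCBr
Why: Lombardo–Takai methylenation converts hindered, enolisable ketones to 1,1-disubstituted alkenes without base, so C6 (α to the ketone) should not epimerise, and a free hydroxyl is tolerated when excess reagent is used.

Step 8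
Reactants: 11 the dienol above
Product: 12 (2S)-2-[(1R,6S)-4-methyl-6-(3-methylbuta-1,3-dien-2-yl)-3-[(triisopropylsilyl)oxy]cyclohex-3-en-1-yl]propanal
Conditions: (n-Pr)4N[RuO4] (5 mol %), N-methylmorpholine N-oxide, 4 Å molecular sieves, CH2Cl2, rt
Reagents that add atoms: none
Why: Ley–Griffith oxidation is neutral, so the aldehyde should form without epimerisation at C10 and without touching the diene or the silyl enol ether.

Step 9
Reactants: 12 the dienyl aldehyde above
Product: 14 (2E)-2-[(1S,2R,4aS,8aR)-2-hydroxy-1,6-dimethyl-7-[(triisopropylsilyl)oxy]-2,3,4a,5,8,8a-hexahydronaphthalen-4(1H)-ylidene]propan-1-ol, via bis(boronate) 13 (not isolated)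
Conditions: Ni(cod)2 (10 mol %), P(SiMe3)3 (15 mol %), B2pin2 (1.3 equiv), THF, rt; then NaOH aq., H2O2, 0 °C
Reagents that add atoms: bis(pinacolato)diboron (atoms retained in 13 only), CC1(C)OB(OC1(C)C)B1OC(C)(C)C(C)(C)O1; hydrogen peroxide (the C12 oxygen), OO
Why: Proposed new method: zerovalent nickel binds the s-cis diene and the aldehyde and couples C9 with the diene terminus C8 by oxidative cyclisation, giving an oxanickelacycle whose η3-allyl unit (C7–C11–C12) is held to nickel through the C9 alkoxide; σ-bond metathesis with B2pin2 at Ni–O and C–B reductive elimination at the unsubstituted terminus C12 should then release 13 and zerovalent nickel, and peroxide turns C–B into C–OH. The closest known reaction types are the intermolecular Ni(cod)2/P(SiMe3)3-catalysed borylative 4,1-coupling of 1,3-dienes, aldehydes and B2pin2 and the nickel-catalysed cyclisations of dienyl aldehydes with hydrosilanes or silylstannanes; the new element is ring closure with a diene tethered through its internal carbon. Ring B closes as a six-membered carbocycle in a 6-endo sense (C7 and C8 both become ring atoms) through a chair-like bicyclic transition state in which C2 on C1 and the C10 methyl group are equatorial and the C9 oxygen is axial because it must bridge to nickel on C7. The new C9 centre is therefore expected cis to the C10 methyl group (it is erased in step 12), while the C7=C11 geometry is fixed by the chelate: C8 sits anti on the allyl unit and so ends cis to C12, with C6 cis to the methyl group. The step needs C8 and not C12 to attack (six- against seven-membered ring), boron to go to C12 and not C7 (C7 is fully substituted, which also blocks syn/anti isomerisation of the allyl unit), and coupling to outrun 1,4-diboration of the diene, which the intramolecular aldehyde should secure.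

Step 10
Reactants: 14 the diol above
Product: 15 (2E)-2-[(1S,2R,4aR,8aR)-2-hydroxy-1,6-dimethyl-7-oxo-2,3,4a,7,8,8a-hexahydronaphthalen-4(1H)-ylidene]propan-1-ol
Conditions: Pd(OAc)2 (1.1 equiv), MeCN/DMSO, rt to 40 °C
Reagents that add atoms: none
Why: Saegusa–Ito oxidation: the silyl enol ether should transmetallate to a palladium enolate and β-hydride elimination toward C5 unveils the conjugated 2-methyl enone regiospecifically; it is run before formylation so that no allylic ester meets palladium.

Step 11
Reactants: 15 the enone diol above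
Product: 16 (2E)-2-[(1S,2R,4aR,8aR)-2-hydroxy-1,6-dimethyl-7-oxo-2,3,4a,7,8,8a-hexahydronaphthalen-4(1H)-ylidene]propyl formate
Conditions: HCO2CH2CF3 (excess), THF, 40 °C
Reagents that add atoms: 2,2,2-trifluoroethyl formate, O=COCC(F)(F)F
Why: Acyl transfer from an activated formate should be selective for the unhindered primary allylic alcohol over the hindered axial C9 hydroxyl (chemoselective formylation).

Step 12
Reactants: 16 the hydroxy formate above
Product: 17 (2E)-2-[(1S,4aR,8aR)-1,6-dimethyl-2,7-dioxo-2,3,4a,7,8,8a-hexahydronaphthalen-4(1H)-ylidene]propyl formate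
Conditions: Dess–Martin periodinane, NaHCO3, CH2Cl2, 0 °C to rt; used at once
Reagents that add atoms: none
Why: Buffered Dess–Martin oxidation removes the C9 configuration left by the ring closure under conditions that should not move the C7=C11 bond into conjugation.

Step 13
Reactants: 17 the enedione above
Product: 18 (2E)-2-[(1S,2S,4aR,7S,8aR)-2,7-dihydroxy-1,6-dimethyl-2,3,4a,7,8,8a-hexahydronaphthalen-4(1H)-ylidene]propyl formate
Conditions: NaBH4, CeCl3·7H2O, MeOH, −78 °C
Reagents that add atoms: none
Why: Luche reduction (1,2-selective at the enone): in the cis-fused dione hydride should reach both carbonyls from the convex face, the face of the ring-fusion hydrogens (axial attack at C9), which places the C3 and C9 hydroxyls on the concave face as required, the C9 hydroxyl equatorial and trans to the C10 methyl group.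

Step 14
Reactants: 18 the diol above
Product: 19 (2E)-2-[(1S,2S,4aR,7S,8aR)-2,7-bis(acetyloxy)-1,6-dimethyl-2,3,4a,7,8,8a-hexahydronaphthalen-4(1H)-ylidene]propyl formate (target)
Conditions: Ac2O, pyridine, DMAP (cat.), CH2Cl2, 0 °C to rt
Reagents that add atoms: acetic anhydride, CC(=O)OC(C)=O
Why: Standard acetylation of the two secondary alcohols; the formate should be inert to acetic anhydride under these conditions.

**Compound list**

1 | methyl (R)-3-hydroxy-2-methylpropanoate | COC(=O)[C@H](C)CO | starting material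
2 | methyl (R)-3-[(tert-butyldimethylsilyl)oxy]-2-methylpropanoate | COC(=O)[C@H](C)CO[Si](C)(C)C(C)(C)C | intermediate
3 | (R)-3-[(tert-butyldimethylsilyl)oxy]-2-methylpropanal | O=C[C@H](C)CO[Si](C)(C)C(C)(C)C | intermediate
4 | methyl (2Z,4S)-5-[(tert-butyldimethylsilyl)oxy]-4-methylpent-2-enoate | COC(=O)/C=C\[C@H](C)CO[Si](C)(C)C(C)(C)C | intermediate (not isolated)
5 | (5S)-5-methyl-5,6-dihydro-2H-pyran-2-one | O=C1C=C[C@H](C)CO1 | intermediate
6 | 3-methylbut-3-en-2-one | CC(=O)C(C)=C | starting material
7 | triisopropyl[(3-methylbuta-1,3-dien-2-yl)oxy]silane | C=C(C)C(=C)O[Si](C(C)C)(C(C)C)C(C)C | intermediate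
8 | (4S,4aS,8aS)-4,7-dimethyl-6-[(triisopropylsilyl)oxy]-3,4,4a,5,8,8a-hexahydro-1H-isochromen-1-one | CC1=C(O[Si](C(C)C)(C(C)C)C(C)C)C[C@H]2[C@H](C)COC(=O)[C@H]2C1 | intermediate
9 | bromomagnesium salt of the 1-isopropenyl hemiketal of 8 (C7 epimers) | CC1=C(O[Si](C(C)C)(C(C)C)C(C)C)C[C@H]2[C@H](C)COC(O[Mg]Br)(C(C)=C)[C@H]2C1 | intermediate (not isolated)
10 | 1-[(1S,6S)-6-[(2S)-1-hydroxypropan-2-yl]-3-methyl-4-[(triisopropylsilyl)oxy]cyclohex-3-en-1-yl]-2-methylprop-2-en-1-one | CC1=C(O[Si](C(C)C)(C(C)C)C(C)C)C[C@@H]([C@H](C)CO)[C@@H](C(=O)C(C)=C)C1 | intermediate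
11 | (2S)-2-[(1R,6S)-4-methyl-6-(3-methylbuta-1,3-dien-2-yl)-3-[(triisopropylsilyl)oxy]cyclohex-3-en-1-yl]propan-1-ol | CC1=C(O[Si](C(C)C)(C(C)C)C(C)C)C[C@@H]([C@H](C)CO)[C@@H](C(=C)C(C)=C)C1 | intermediate
12 | (2S)-2-[(1R,6S)-4-methyl-6-(3-methylbuta-1,3-dien-2-yl)-3-[(triisopropylsilyl)oxy]cyclohex-3-en-1-yl]propanal | CC1=C(O[Si](C(C)C)(C(C)C)C(C)C)C[C@@H]([C@H](C)C=O)[C@@H](C(=C)C(C)=C)C1 | intermediate
13 | C9-O-boryl, C12-boryl bis(pinacol boronate) of 14 | CC1=C(O[Si](C(C)C)(C(C)C)C(C)C)C[C@H]2[C@H](C)[C@H](OB3OC(C)(C)C(C)(C)O3)C/C(=C(/C)CB3OC(C)(C)C(C)(C)O3)[C@H]2C1 | intermediate (not isolated)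
14 | (2E)-2-[(1S,2R,4aS,8aR)-2-hydroxy-1,6-dimethyl-7-[(triisopropylsilyl)oxy]-2,3,4a,5,8,8a-hexahydronaphthalen-4(1H)-ylidene]propan-1-ol | CC1=C(O[Si](C(C)C)(C(C)C)C(C)C)C[C@H]2[C@H](C)[C@H](O)C/C(=C(/C)CO)[C@H]2C1 | intermediate
15 | (2E)-2-[(1S,2R,4aR,8aR)-2-hydroxy-1,6-dimethyl-7-oxo-2,3,4a,7,8,8a-hexahydronaphthalen-4(1H)-ylidene]propan-1-ol | O=C1C[C@H]2[C@H](C)[C@H](O)C/C(=C(/C)CO)[C@H]2C=C1C | intermediate
16 | (2E)-2-[(1S,2R,4aR,8aR)-2-hydroxy-1,6-dimethyl-7-oxo-2,3,4a,7,8,8a-hexahydronaphthalen-4(1H)-ylidene]propyl formate | O=C1C[C@H]2[C@H](C)[C@H](O)C/C(=C(/C)COC=O)[C@H]2C=C1C | intermediate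
17 | (2E)-2-[(1S,4aR,8aR)-1,6-dimethyl-2,7-dioxo-2,3,4a,7,8,8a-hexahydronaphthalen-4(1H)-ylidene]propyl formate | O=C1C[C@H]2[C@H](C)C(=O)C/C(=C(/C)COC=O)[C@H]2C=C1C | intermediate
18 | (2E)-2-[(1S,2S,4aR,7S,8aR)-2,7-dihydroxy-1,6-dimethyl-2,3,4a,7,8,8a-hexahydronaphthalen-4(1H)-ylidene]propyl formate | O[C@H]1C[C@H]2[C@H](C)[C@@H](O)C/C(=C(/C)COC=O)[C@H]2C=C1C | intermediate
19 | (2E)-2-[(1S,2S,4aR,7S,8aR)-2,7-bis(acetyloxy)-1,6-dimethyl-2,3,4a,7,8,8a-hexahydronaphthalen-4(1H)-ylidene]propyl formate | CC(=O)O[C@H]1C[C@H]2[C@H](C)[C@@H](OC(C)=O)C/C(=C(/C)COC=O)[C@H]2C=C1C | target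

**Count**

Total step count: 14. Longest linear sequence: 13 steps (steps 1–3 and 5–14; the diene branch is step 4).

**Steps most likely to fail**

1. Step 9 (Proposed new method). What may go wrong: nickel-catalysed 1,4-diboration of the diene or simple reduction/borylation of the aldehyde may outrun the coupling; closure may take place through C12 to a seven-membered ring; the allyl unit may isomerise and erode the alkene geometry; the twisted, hindered diene may bind nickel poorly. Fallback with known chemistry, setting out from lactone 8 and coming back at dione 17: MeLi at −78 °C opens 8 to the methyl ketone F1, which is oxidised with (n-Pr)4N[RuO4]/N-methylmorpholine N-oxide to the keto aldehyde F2. An amine-catalysed (L-proline) enolexo intramolecular aldol reaction then closes ring B through the same C8–C9 bond to the ketol F3, whose hydroxyl is silylated (Et3SiCl, imidazole) to the triethylsilyl ether F4. A Horner–Wadsworth–Emmons reaction with triethyl 2-phosphonopropionate and NaH gives the tetrasubstituted enoate F5, in which the ester is expected on the less hindered C8 side (isomers separated). i-Bu2AlH reduces it to the allylic alcohol F6, Pd(OAc)2 unveils the enone F7, HCO2CH2CF3 gives the formate F8, and HF·pyridine frees the C9 alcohol F9. Dess–Martin oxidation then gives 17, so the C9 configuration from the aldol is immaterial.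

2. Step 5. What may go wrong: the weakly activated lactone may react sluggishly; the orientation directed by the C4 methyl group may compete; a stepwise Lewis-acid pathway may end in protodesilylation or a trans ring fusion. Fallback, setting out from 5 and 6 and coming back at 8: an anionic double Michael annulation, in which polar bond formation and not orbital coefficients fixes the regiochemistry. LiN(i-Pr)2 deprotonates 6 at its methyl group at −78 °C; the cross-conjugated lithium dienolate adds to C1 of 5 anti to the methyl group; the lactone enolate closes onto the enone terminus C5 to give the lithium enolate F10, which is O-silylated in the same flask with i-Pr3SiOTf to give 8.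

3. Step 13. What may go wrong: the formate may be lost to borohydride or methanolysis; facial selectivity may be incomplete at one of the two carbonyls; the C7=C11 bond of 17 may migrate into conjugation with the C9 ketone before reduction. Fallback, setting out from 16 and coming back at 19, which sets C9 by substitution and C3 by reagent control and never forms the dione: Mitsunobu inversion of the axial C9 alcohol with acetic acid (PPh3, diisopropyl azodicarboxylate) gives the inverted acetate F11. Reduction of the enone with (R)-2-methyl-CBS-oxazaborolidine and catecholborane gives the (S)-allylic alcohol F12. Acetylation (Ac2O, pyridine) gives 19.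

**Further compounds**

F1 | step 9 | 1-[(1S,6S)-6-[(2S)-1-hydroxypropan-2-yl]-3-methyl-4-[(triisopropylsilyl)oxy]cyclohex-3-en-1-yl]ethan-1-one | CC1=C(O[Si](C(C)C)(C(C)C)C(C)C)C[C@@H]([C@H](C)CO)[C@@H](C(C)=O)C1
F2 | step 9 | (2S)-2-[(1S,6S)-6-acetyl-4-methyl-3-[(triisopropylsilyl)oxy]cyclohex-3-en-1-yl]propanal | CC1=C(O[Si](C(C)C)(C(C)C)C(C)C)C[C@@H]([C@H](C)C=O)[C@@H](C(C)=O)C1
F3 | step 9 | cis-fused ketol: 2-hydroxy-1,6-dimethyl-7-[(triisopropylsilyl)oxy]-1,2,3,4a,5,8,8a-heptahydronaphthalen-4-one, hydroxyl equatorial and trans to the C10 methyl | CC1=C(O[Si](C(C)C)(C(C)C)C(C)C)C[C@H]2[C@H](C)[C@@H](O)CC(=O)[C@H]2C1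
F4 | step 9 | triethylsilyl ether of F3 | CC1=C(O[Si](C(C)C)(C(C)C)C(C)C)C[C@H]2[C@H](C)[C@@H](O[Si](CC)(CC)CC)CC(=O)[C@H]2C1
F5 | step 9 | ethyl (2E)-2-(ring B ylidene)propanoate from F4, ester cis to C8 | CC1=C(O[Si](C(C)C)(C(C)C)C(C)C)C[C@H]2[C@H](C)[C@@H](O[Si](CC)(CC)CC)C/C(=C(/C)C(=O)OCC)[C@H]2C1
F6 | step 9 | allylic alcohol from F5 | CC1=C(O[Si](C(C)C)(C(C)C)C(C)C)C[C@H]2[C@H](C)[C@@H](O[Si](CC)(CC)CC)C/C(=C(/C)CO)[C@H]2C1
F7 | step 9 | enone from F6 (C9 triethylsilyl ether, C12 alcohol) | O=C1C[C@H]2[C@H](C)[C@@H](O[Si](CC)(CC)CC)C/C(=C(/C)CO)[C@H]2C=C1C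
F8 | step 9 | formate of F7 | O=C1C[C@H]2[C@H](C)[C@@H](O[Si](CC)(CC)CC)C/C(=C(/C)COC=O)[C@H]2C=C1C
F9 | step 9 | C9 epimer of 16 (free C9 alcohol, enone, formate) | O=C1C[C@H]2[C@H](C)[C@@H](O)C/C(=C(/C)COC=O)[C@H]2C=C1C
F10 | step 5 | lithium enolate of the double Michael adduct (O-lithio analogue of 8) | CC1=C(O[Li])C[C@H]2[C@H](C)COC(=O)[C@H]2C1
F11 | step 13 | (2E)-2-[(1S,2S,4aR,8aR)-2-(acetyloxy)-1,6-dimethyl-7-oxo-2,3,4a,7,8,8a-hexahydronaphthalen-4(1H)-ylidene]propyl formate | O=C1C[C@H]2[C@H](C)[C@@H](OC(C)=O)C/C(=C(/C)COC=O)[C@H]2C=C1C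
F12 | step 13 | (2E)-2-[(1S,2S,4aR,7S,8aR)-2-(acetyloxy)-7-hydroxy-1,6-dimethyl-2,3,4a,7,8,8a-hexahydronaphthalen-4(1H)-ylidene]propyl formate | O[C@H]1C[C@H]2[C@H](C)[C@@H](OC(C)=O)C/C(=C(/C)COC=O)[C@H]2C=C1C
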